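**Retrosynthetic overview**
- Feature: ring B is a 5-pentylpyrogallol. It has oxygens on the adjacent carbons C1', C2' and C3', hydrogens on C4' and C6', and pentyl on C5'. Only the outer oxygen on C1' carries the ring A acyl group, so ring B is built with O–C1' born as a free phenol and O–C2'/O–C3' born as benzyl ethers.
- Last cuts: one acidic hydrogenation takes back all benzyl groups and the benzylic C=O, which becomes the first CH2 of the pentyl chain. The depside bond C(=O)–O–C1' is then cut to a 2-O-benzyl ring A acid chloride and a monophenol.
- Key cut: C1'–C6' and C4'–C5' of ring B, leading back to 3,4-bis(benzyloxy)furan and hept-1-yn-3-one. The forward reaction is a [4+2] cycloaddition followed by Lewis-acid opening of the oxygen bridge, and the furan oxygen becomes HO–C1'.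
- Ring order: the furan ring is made first (double Claisen condensation of diglycolate with oxalate) and ring B second. Ring A is bought as 5-propylresorcinol and only decorated (formylation, 4-O-methylation, 2-O-benzylation, oxidation).

Key step: step 6

Remark: ring B locants are C1' (acyloxy carbon), C2' and C3' (hydroxyl carbons), C4' (H), C5' (pentyl carbon) and C6' (H). The target is achiral, and the stereocentres of the few racemic intermediates are erased later.

Step 1
Reactants: 1 dimethyl diglycolate (dimethyl 2,2'-oxydiacetate); 2 dimethyl oxalate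
Product: 4 dimethyl 3,4-dihydroxyfuran-2,5-dicarboxylate, via disodium furandiolate 3 (not isolated)
Conditions: NaOMe (2.5 equiv), MeOH, reflux; then 2 M HCl, 0 °C
Reagents that add atoms: none
Why: Double Claisen (Hinsberg-type) condensation, in which both CH2 groups flanking the ether oxygen of 1 are acylated by the two ester carbonyls of 2 and the resulting dione enolizes to the aromatic furandiolate, whose salt formation drives the equilibrium.

Step 2
Reactants: 4 dimethyl 3,4-dihydroxyfuran-2,5-dicarboxylate
Product: 5 dimethyl 3,4-bis(benzyloxy)furan-2,5-dicarboxylate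
Conditions: BnBr (2.4 equiv), K2CO3 (3 equiv), DMF, 70 °C
Reagents that add atoms: benzyl bromide BrCc1ccccc1
Why: Williamson ether synthesis, in which the two acidic enolic hydroxyls are deprotonated by K2CO3 and alkylated on oxygen by SN2, since C-alkylation at the fully substituted alpha carbons would cost the furan aromaticity.

Step 3
Reactants: 5 dimethyl 3,4-bis(benzyloxy)furan-2,5-dicarboxylate
Product: 7 3,4-bis(benzyloxy)furan-2,5-dicarboxylic acid, via disodium dicarboxylate 6 (not isolated)
Conditions: NaOH (aq, 4 equiv), THF–MeOH, 60 °C; then 2 M HCl, 0 °C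
Reagents that add atoms: sodium hydroxide [Na+].[OH-]
Why: Saponification (acyl-oxygen ester hydrolysis) of two unhindered methyl esters, to which benzyl ethers and the furan ring are inert.

Step 4
Reactants: 7 3,4-bis(benzyloxy)furan-2,5-dicarboxylic acid
Product: 8 3,4-bis(benzyloxy)furan
Conditions: Cu powder (0.3 equiv), quinoline, 190 °C, under argon
Reagents that add atoms: none
Why: Copper-mediated protodecarboxylation of furan-2-carboxylic acids through furyl–copper species that are protonated in the medium, which is the established access to 3,4-dialkoxyfurans and leaves aryl-type benzyl ethers untouched.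

Step 5
Reactants: 9 hept-1-yn-3-ol (racemic, commercial)
Product: 10 hept-1-yn-3-one
Conditions: IBX (1.5 equiv), EtOAc, 75 °C; filter, concentrate cold
Reagents that add atoms: none
Why: IBX oxidation of a secondary propargylic alcohol under neutral, nucleophile-free conditions, so that the sensitive terminal ynone is not exposed to Michael donors.

Step 6
Reactants: 8 3,4-bis(benzyloxy)furan; 10 hept-1-yn-3-one
Product: 12 1-[3,4-bis(benzyloxy)-5-hydroxyphenyl]pentan-1-one, via oxanorbornadiene 11 (not isolated)
Conditions: 10 (1.3 equiv), PhMe, 40 °C, under argon, dark; then ZnI2 (0.2 equiv), CH2Cl2, 4 Å MS, 0 °C → rt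
Reagents that add atoms: none
Why: The electron-rich furan 8 (donor oxygens on both beta carbons) and the electron-poor terminal ynone 10 join in a concerted, suprafacial, normal-electron-demand [4+2] cycloaddition that makes C4'–C5' and C1'–C6' in one event and so closes the six-membered carbocycle of ring B intermolecularly as the 7-oxanorbornadiene 11, the known Diels–Alder behaviour of 3,4-dialkoxyfurans towards acceptor alkynes. The furan is symmetric, so only one constitutional adduct can form, and the two bridgehead stereocentres of 11 (racemic, cis by the geometry of the bicycle) vanish on aromatization, so no stereocontrol element is needed. ZnI2 then ionizes one bridgehead C–O bond to a cyclohexadienyl (arenium-type) cation, which loses the proton geminal to the remaining oxygen, the known acid-promoted isomerization of oxanorbornadienes to phenols. The selectivity needed is the direction of this opening: cleavage at C4', the bridgehead beside the acyl-bearing C5', spreads the charge over C4', C6' and C2' (at C2' as an oxocarbenium ion of the benzyloxy group) and leaves the acyl group on an uncharged carbon, whereas cleavage at C1' would place charge on C5', alpha to the ketone, which is the same bias that makes an acyl group meta-directing. The former furan oxygen therefore stays on C1', meta to the ketone, as the single free hydroxyl beside two benzyl ethers. Keeping the cycloaddition free of acid with the ynone in excess, and adding the dry Lewis acid only when 8 is consumed, holds back conjugate addition of the furan alpha carbon to the ynone, a second cycloaddition on the strained enone bond of 11 and hydrolysis of the enol ethers.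

Step 7
Reactants: 13 5-propylbenzene-1,3-diol (divarinol, commercial)
Product: 15 2,4-dihydroxy-6-propylbenzaldehyde, via aryl iminium chloride 14 (not isolated)
Conditions: POCl3 (1.5 equiv), DMF, 0 °C → rt; then ice-water
Reagents that add atoms: N,N-dimethylformamide CN(C)C=O; water O
Why: Vilsmeier–Haack formylation, in which the chloroiminium ion attacks the position ortho to one hydroxyl and para to the other (the site at which 5-alkylresorcinols are known to formylate) and water hydrolyses the iminium salt to the aldehyde.

Step 8
Reactants: 15 2,4-dihydroxy-6-propylbenzaldehyde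
Product: 16 2-hydroxy-4-methoxy-6-propylbenzaldehyde
Conditions: MeI (1.05 equiv), K2CO3 (1.1 equiv), acetone, rt
Reagents that add atoms: iodomethane CI
Why: Selective Williamson O-methylation, because the 2-hydroxyl is locked in a six-membered hydrogen bond to the aldehyde and is less acidic and less nucleophilic than the para 4-hydroxyl, which takes up the single equivalent of MeI.

Step 9
Reactants: 16 2-hydroxy-4-methoxy-6-propylbenzaldehyde
Product: 17 2-(benzyloxy)-4-methoxy-6-propylbenzaldehyde
Conditions: BnBr (1.2 equiv), K2CO3 (2 equiv), DMF, 60 °C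
Reagents that add atoms: benzyl bromide BrCc1ccccc1
Why: Williamson ether synthesis under slightly more forcing conditions (polar aprotic solvent, heat), which breaks the hydrogen bond and alkylates the only remaining hydroxyl.

Step 10
Reactants: 17 2-(benzyloxy)-4-methoxy-6-propylbenzaldehyde
Product: 18 2-(benzyloxy)-4-methoxy-6-propylbenzoic acid
Conditions: NaClO2, NaH2PO4, 2-methylbut-2-ene (excess), t-BuOH–H2O, rt
Reagents that add atoms: sodium chlorite NaClO2 [Na+].[O-]Cl=O
Why: Pinnick oxidation, in which chlorous acid adds to the aldehyde and fragments to the acid while the alkene scavenger removes hypochlorous acid before it can chlorinate the electron-rich ring.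

Step 11
Reactants: 18 2-(benzyloxy)-4-methoxy-6-propylbenzoic acid; 12 1-[3,4-bis(benzyloxy)-5-hydroxyphenyl]pentan-1-one
Product: 20 2,3-bis(benzyloxy)-5-pentanoylphenyl 2-(benzyloxy)-4-methoxy-6-propylbenzoate, via acid chloride 19 (not isolated)
Conditions: (COCl)2 (1.5 equiv), DMF (cat.), CH2Cl2, 0 °C → rt, evaporate; then 12, Et3N (2 equiv), DMAP (0.2 equiv), CH2Cl2, 0 °C → rt
Reagents that add atoms: none
Why: Acid chloride formation followed by DMAP-catalysed O-acylation (nucleophilic acyl substitution), which can only reach O–C1' because it is the sole free hydroxyl of 12, and the donor-substituted aroyl chloride is activated enough to overcome its two ortho groups.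

Step 12
Reactants: 20 2,3-bis(benzyloxy)-5-pentanoylphenyl 2-(benzyloxy)-4-methoxy-6-propylbenzoate
Product: 23 peruvinide C (2,3-dihydroxy-5-pentylphenyl 2-hydroxy-4-methoxy-6-propylbenzoate), via triphenol ketone 21 (not isolated), via benzylic alcohol 22 (not isolated)
Conditions: H2 (3 atm), 10% Pd/C, EtOAc–AcOH, HClO4 (cat.), rt → 40 °C; filter under argon, no basic wash
Reagents that add atoms: none
Why: Catalytic hydrogenolysis over Pd/C first cleaves the three benzyl ethers, and in the acidic medium the aryl ketone para to the freed C2' hydroxyl is hydrogenated to the benzylic alcohol and hydrogenolysed through a para-hydroxy-stabilised benzylic cation to CH2, while the doubly ortho-substituted aryl ester, the methyl ether and the arenes persist and the absence of base and of alcohol solvent holds back acyl migration from O–C1' to O–C2' and transesterification.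

**Compound list**
1 | dimethyl diglycolate | COC(=O)COCC(=O)OC | starting material
2 | dimethyl oxalate | COC(=O)C(=O)OC | starting material
3 | disodium 2,5-bis(methoxycarbonyl)furan-3,4-diolate (formed and consumed in the flask) | COC(=O)c1oc(C(=O)OC)c([O-])c1[O-].[Na+].[Na+] | intermediate
4 | dimethyl 3,4-dihydroxyfuran-2,5-dicarboxylate | COC(=O)c1oc(C(=O)OC)c(O)c1O | intermediate
5 | dimethyl 3,4-bis(benzyloxy)furan-2,5-dicarboxylate | COC(=O)c1oc(C(=O)OC)c(OCc2ccccc2)c1OCc1ccccc1 | intermediate
6 | disodium 3,4-bis(benzyloxy)furan-2,5-dicarboxylate (formed and consumed in the flask) | [Na+].[Na+].[O-]C(=O)c1oc(C([O-])=O)c(OCc2ccccc2)c1OCc1ccccc1 | intermediate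
7 | 3,4-bis(benzyloxy)furan-2,5-dicarboxylic acid | OC(=O)c1oc(C(=O)O)c(OCc2ccccc2)c1OCc1ccccc1 | intermediate
8 | 3,4-bis(benzyloxy)furan | c1occ(OCc2ccccc2)c1OCc1ccccc1 | intermediate
9 | hept-1-yn-3-ol (racemic) | CCCCC(O)C#C | starting material
10 | hept-1-yn-3-one | CCCCC(=O)C#C | intermediate
11 | 1-[5,6-bis(benzyloxy)-7-oxabicyclo[2.2.1]hepta-2,5-dien-2-yl]pentan-1-one (racemic, formed and consumed in the flask) | CCCCC(=O)C1=CC2OC1C(OCc1ccccc1)=C2OCc1ccccc1 | intermediate
12 | 1-[3,4-bis(benzyloxy)-5-hydroxyphenyl]pentan-1-one | CCCCC(=O)c1cc(O)c(OCc2ccccc2)c(OCc2ccccc2)c1 | intermediate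
13 | 5-propylbenzene-1,3-diol | CCCc1cc(O)cc(O)c1 | starting material
14 | (2,4-dihydroxy-6-propylbenzylidene)dimethyliminium chloride (formed and consumed in the flask) | CCCc1cc(O)cc(O)c1C=[N+](C)C.[Cl-] | intermediate
15 | 2,4-dihydroxy-6-propylbenzaldehyde | CCCc1cc(O)cc(O)c1C=O | intermediate
16 | 2-hydroxy-4-methoxy-6-propylbenzaldehyde | CCCc1cc(OC)cc(O)c1C=O | intermediate
17 | 2-(benzyloxy)-4-methoxy-6-propylbenzaldehyde | CCCc1cc(OC)cc(OCc2ccccc2)c1C=O | intermediate
18 | 2-(benzyloxy)-4-methoxy-6-propylbenzoic acid | CCCc1cc(OC)cc(OCc2ccccc2)c1C(=O)O | intermediate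
19 | 2-(benzyloxy)-4-methoxy-6-propylbenzoyl chloride (formed and consumed in the flask) | CCCc1cc(OC)cc(OCc2ccccc2)c1C(=O)Cl | intermediate
20 | 2,3-bis(benzyloxy)-5-pentanoylphenyl 2-(benzyloxy)-4-methoxy-6-propylbenzoate | CCCCC(=O)c1cc(OC(=O)c2c(CCC)cc(OC)cc2OCc2ccccc2)c(OCc2ccccc2)c(OCc2ccccc2)c1 | intermediate
21 | 2,3-dihydroxy-5-pentanoylphenyl 2-hydroxy-4-methoxy-6-propylbenzoate (formed and consumed in the flask) | CCCCC(=O)c1cc(O)c(O)c(OC(=O)c2c(O)cc(OC)cc2CCC)c1 | intermediate
22 | 2,3-dihydroxy-5-(1-hydroxypentyl)phenyl 2-hydroxy-4-methoxy-6-propylbenzoate (racemic, formed and consumed in the flask) | CCCCC(O)c1cc(O)c(O)c(OC(=O)c2c(O)cc(OC)cc2CCC)c1 | intermediate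
23 | peruvinide C | CCCCCc1cc(O)c(O)c(OC(=O)c2c(O)cc(OC)cc2CCC)c1 | target

Total step count: 12
Longest linear sequence: 7 (steps 1, 2, 3, 4, 6, 11, 12)

**Steps most likely to fail**

**1. Step 6.**
- What may go wrong: conjugate addition of the furan alpha carbon to the ynone in place of cycloaddition, a second cycloaddition onto the strained adduct, bridge opening in the wrong direction, or hydrolysis of the enol ethers.
- Fallback (sets out from 8, returns at 12): furan 8 is combined with commercial hept-1-en-3-one (C=CC(=O)CCCC) under ZnI2 catalysis in CH2Cl2. This is the known Diels–Alder reaction of the furan with an alkene dienophile. It gives 1-[5,6-bis(benzyloxy)-7-oxabicyclo[2.2.1]hept-5-en-2-yl]pentan-1-one F1 as a racemic endo/exo mixture, and both isomers are usable.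
- An equilibrating base (KOt-Bu, THF–t-BuOH, 0 °C) lets the ketone enolize towards the ring. The bridge oxygen is then expelled by E1cB from the beta carbon, which is by connectivity the bridgehead next to the acyl-bearing carbon. The product is 1-[3,4-bis(benzyloxy)-5-hydroxycyclohexa-1,3-dien-1-yl]pentan-1-one F2, so the direction of opening no longer depends on cation stability.
- Prompt oxidation of the allylic alcohol (Dess–Martin periodinane, NaHCO3, CH2Cl2) gives 2,3-bis(benzyloxy)-5-pentanoylcyclohexa-2,4-dien-1-one F3. This tautomerizes in the flask to phenol 12.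

**2. Step 12.**
- What may go wrong: the deoxygenation stalls at the ketone or alcohol stage, or long exposure to acid brings acyl migration to O–C2' or cleavage of the depside ester.
- Fallback (sets out from 12, returns at 23): the ketone is removed before the ester exists. NaBH4 in MeOH at 0 °C gives 1-[3,4-bis(benzyloxy)-5-hydroxyphenyl]pentan-1-ol F4.
- Ionic hydrogenation (Et3SiH, CF3CO2H, CH2Cl2, −20 °C) proceeds through the benzylic cation stabilised by the para benzyloxy group and gives 3,4-bis(benzyloxy)-5-pentylphenol F5.
- Acylation of F5 with acid chloride 19, made from 18 as in step 11, gives 2,3-bis(benzyloxy)-5-pentylphenyl 2-(benzyloxy)-4-methoxy-6-propylbenzoate F6. A neutral hydrogenolysis (H2, Pd/C, EtOAc, rt) then removes the three benzyl groups to give 23.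

**3. Step 11.**
- What may go wrong: acylation is slow because both partners carry ortho substituents, or the ortho benzyl group is lost or the acid chloride is hydrolysed during activation.
- Fallback (sets out from 16 and 12, returns at 21 and so at 23): aldehyde 16 is oxidized without benzylation (NaClO2, sulfamic acid, aqueous dioxane; Lindgren oxidation) to 2-hydroxy-4-methoxy-6-propylbenzoic acid F7.
- This smaller acid, whose ortho hydroxyl is masked by its hydrogen bond to the carboxyl group, is condensed with 12 through the mixed trifluoroacetic anhydride (trifluoroacetic anhydride, toluene, rt). The product is 2,3-bis(benzyloxy)-5-pentanoylphenyl 2-hydroxy-4-methoxy-6-propylbenzoate F8.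
- Under the conditions of step 12, F8 loses its two benzyl groups to give 21 and runs on to 23.

Further compounds
F1 | step 6 | 1-[5,6-bis(benzyloxy)-7-oxabicyclo[2.2.1]hept-5-en-2-yl]pentan-1-one (racemic endo/exo mixture) | CCCCC(=O)C1CC2OC1C(OCc1ccccc1)=C2OCc1ccccc1
F2 | step 6 | 1-[3,4-bis(benzyloxy)-5-hydroxycyclohexa-1,3-dien-1-yl]pentan-1-one (racemic) | CCCCC(=O)C1=CC(OCc2ccccc2)=C(OCc2ccccc2)C(O)C1
F3 | step 6 | 2,3-bis(benzyloxy)-5-pentanoylcyclohexa-2,4-dien-1-one | CCCCC(=O)C1=CC(OCc2ccccc2)=C(OCc2ccccc2)C(=O)C1
F4 | step 12 | 1-[3,4-bis(benzyloxy)-5-hydroxyphenyl]pentan-1-ol (racemic) | CCCCC(O)c1cc(O)c(OCc2ccccc2)c(OCc2ccccc2)c1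
F5 | step 12 | 3,4-bis(benzyloxy)-5-pentylphenol | CCCCCc1cc(O)c(OCc2ccccc2)c(OCc2ccccc2)c1
F6 | step 12 | 2,3-bis(benzyloxy)-5-pentylphenyl 2-(benzyloxy)-4-methoxy-6-propylbenzoate | CCCCCc1cc(OC(=O)c2c(CCC)cc(OC)cc2OCc2ccccc2)c(OCc2ccccc2)c(OCc2ccccc2)c1
F7 | step 11 | 2-hydroxy-4-methoxy-6-propylbenzoic acid | CCCc1cc(OC)cc(O)c1C(=O)O
F8 | step 11 | 2,3-bis(benzyloxy)-5-pentanoylphenyl 2-hydroxy-4-methoxy-6-propylbenzoate | CCCCC(=O)c1cc(OC(=O)c2c(O)cc(OC)cc2CCC)c(OCc2ccccc2)c(OCc2ccccc2)c1
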